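**Plan**

- Retrosynthesis: the four phenols are masked as methyl ethers and the saturated chain is traced back to a 2,7-dienone. This is cut at C2=C3 and C7=C8 into an aryl vinyl ketone, cyclopentene and methyl eugenol. The vinyl ketone is cut at C1–C2 into 2,6-dimethoxybenzaldehyde and a vinyl nucleophile.
- Enabling feature: the chain C1–C9 between the resorcinol ring (on the C1 ketone) and the catechol ring (on C9) is unbranched and unsubstituted from C2 to C9. C1–C2 therefore maps onto the vinyl ketone, C3–C7 onto the five ring carbons of cyclopentene, and C8–C9 onto the allyl group of methyl eugenol, whose arene is the catechol ring as its dimethyl ether.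
- Forward: aldehyde to allylic alcohol to vinyl ketone (steps 1 and 2). One-flask metathesis then opens cyclopentene onto the ketone (C2=C3) and caps the free end with methyl eugenol (C7=C8) (step 3). Hydrogenation (step 4) and fourfold O-demethylation (step 5) finish the route.
- No ring is formed (both arenes are purchased) and the target has no stereocentre. The carbinol centre of the racemic alcohol is removed by oxidation and both alkene geometries by hydrogenation.

Key step: step 3

Remark on the chemistry: the chain is numbered from the ketone carbon (C1) to the benzylic carbon on the catechol ring (C9). Compound 7 is written as its (2E,7E) isomer, the one expected to predominate; the geometry at C7=C8 is of no consequence.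

**Step 1**
Reactants: 1 2,6-dimethoxybenzaldehyde
Product: 2 rac-1-(2,6-dimethoxyphenyl)prop-2-en-1-ol
Conditions: CH2=CHMgBr (1.3 equiv), THF, 0 °C to rt; sat. aq NH4Cl
Reagents that add atoms: vinylmagnesium bromide, C=C[Mg]Br
Why: Grignard 1,2-addition to a non-enolisable aryl aldehyde, assisted by chelation of magnesium to an ortho methoxy group; the new carbinol centre is racemic and is erased in step 2.

**Step 2**
Reactants: 2 rac-1-(2,6-dimethoxyphenyl)prop-2-en-1-ol
Product: 3 1-(2,6-dimethoxyphenyl)prop-2-en-1-one
Conditions: activated MnO2 (15 equiv), CH2Cl2, rt, dark; filter through Celite, concentrate cold with a trace of BHT, use at once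
Reagents that add atoms: none
Why: MnO2 oxidation of an alcohol that is both allylic and benzylic, run under neutral heterogeneous conditions so that the polymerisable vinyl ketone sees neither acid nor nucleophile.

**Step 3**
Reactants: 3 1-(2,6-dimethoxyphenyl)prop-2-en-1-one; 4 cyclopentene; 5 methyl eugenol (4-allyl-1,2-dimethoxybenzene)
Product: 7 (2E,7E)-1-(2,6-dimethoxyphenyl)-9-(3,4-dimethoxyphenyl)nona-2,7-dien-1-one, via terminal dienone 6 (not isolated)
Conditions: second-generation Hoveyda–Grubbs catalyst RuCl2(=CH-C6H4-2-OiPr)(H2IMes) (3 mol %), 4 (5 equiv), 1,4-benzoquinone (10 mol %), toluene (0.05 M in 3), closed flask, 40 °C; Ar sparge to strip surplus 4; then 5 (3 equiv), further catalyst (2 mol %), 50 °C, slow Ar sweep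
Reagents that add atoms: none
Why: Proposed new method: in the closed first stage the ruthenium methylidene opens cyclopentene by [2+2] cycloaddition and cycloreversion to the alkylidene Ru=CH(CH2)3CH=CH2, which is captured by the electron-poor vinyl ketone 3 to forge the conjugated C2=C3 bond of 6 and return the methylidene, so that this stage releases no by-product. After the surplus cyclopentene is swept out, the terminal alkene of 6 exchanges its methylene with the allyl group of 5 and ethene leaves, which forms the C7=C8 bond of 7. The closest known reaction types are ring-opening cross-metathesis of unstrained cycloalkenes with acrylates or vinyl ketones and cross-metathesis of allylarenes with terminal alkenes; what is new is their ordering in one flask so that one opened ring receives two different caps. No ring is closed and no stereocentre is made; C2=C3 should be E as the more stable conjugated isomer and the geometry at C7=C8 is irrelevant because step 4 removes it. The selectivity needed is end differentiation, that is, against double capping by 3, against direct coupling of 3 with 5 that would skip C3–C7, and against multiple insertion of cyclopentene. It should be secured because 3 meets only ring-opened alkylidenes while 5 is absent, because an enone terminus neither carries the catalyst nor re-enters metathesis whereas every other olefin keeps exchanging, because cyclopentene is in fivefold excess over 3 yet below the concentration at which polypentenamer is stable so that over-inserted chains back-bite to cyclopentene, and because 5 is used in excess.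

**Step 4**
Reactants: 7 (2E,7E)-1-(2,6-dimethoxyphenyl)-9-(3,4-dimethoxyphenyl)nona-2,7-dien-1-one
Product: 8 1-(2,6-dimethoxyphenyl)-9-(3,4-dimethoxyphenyl)nonan-1-one
Conditions: H2 (1 atm), 10% Pd/C, EtOAc, rt
Reagents that add atoms: none
Why: heterogeneous catalytic hydrogenation should saturate both disubstituted alkenes, while the aryl ketone, twisted out of conjugation by its two ortho substituents, and the methyl ethers are expected to stay untouched at 1 atm in a neutral solvent.

**Step 5**
Reactants: 8 1-(2,6-dimethoxyphenyl)-9-(3,4-dimethoxyphenyl)nonan-1-one
Product: 9 malabaricone C, 1-(2,6-dihydroxyphenyl)-9-(3,4-dihydroxyphenyl)nonan-1-one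
Conditions: BBr3 (8 equiv), CH2Cl2, −78 °C to rt; then H2O, 0 °C, work-up under Ar
Reagents that add atoms: none
Why: Lewis-acid cleavage of aryl methyl ethers, in which boron binds each ether oxygen and bromide removes the methyl group by SN2 attack; the two ethers flanking the ketone are helped by chelation, and the ketone and saturated chain are inert.

**Compound list**

1 | 2,6-dimethoxybenzaldehyde | COc1cccc(OC)c1C=O | starting material
2 | rac-1-(2,6-dimethoxyphenyl)prop-2-en-1-ol | C=CC(O)c1c(OC)cccc1OC | intermediate
3 | 1-(2,6-dimethoxyphenyl)prop-2-en-1-one | C=CC(=O)c1c(OC)cccc1OC | intermediate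
4 | cyclopentene | C1=CCCC1 | starting material
5 | methyl eugenol (4-allyl-1,2-dimethoxybenzene) | C=CCc1ccc(OC)c(OC)c1 | starting material
6 | (E)-1-(2,6-dimethoxyphenyl)octa-2,7-dien-1-one | COc1cccc(OC)c1C(=O)/C=C/CCCC=C | intermediate
7 | (2E,7E)-1-(2,6-dimethoxyphenyl)-9-(3,4-dimethoxyphenyl)nona-2,7-dien-1-one | COc1cccc(OC)c1C(=O)/C=C/CCC/C=C/Cc1ccc(OC)c(OC)c1 | intermediate
8 | 1-(2,6-dimethoxyphenyl)-9-(3,4-dimethoxyphenyl)nonan-1-one | COc1cccc(OC)c1C(=O)CCCCCCCCc1ccc(OC)c(OC)c1 | intermediate
9 | malabaricone C, 1-(2,6-dihydroxyphenyl)-9-(3,4-dihydroxyphenyl)nonan-1-one | O=C(CCCCCCCCc1ccc(O)c(O)c1)c1c(O)cccc1O | target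

**Step count**

Total: 5 steps. Longest linear sequence: 5 steps (1 to 9); cyclopentene and methyl eugenol enter as purchased in step 3.

**Steps most likely to fail**

Step 3. The three olefins may scramble statistically. One opened ring may be capped twice by the vinyl ketone, more than one cyclopentene may be inserted, and the allyl group of 5 may migrate into conjugation and give chain-shortened cross products. The catalyst may also die in the dilute first stage. The fallback uses established two-component chemistry, sets out from 3 and comes back at 8. Commercial 3,4-dimethoxyphenylmagnesium bromide is coupled with 8-bromooct-1-ene under iron catalysis (Fe(acac)3, TMEDA, THF, 0 °C; Kumada-type aryl Grignard–alkyl bromide coupling) to give 8-(3,4-dimethoxyphenyl)oct-1-ene F1. Ordinary cross-metathesis of F1 with 3 (same ruthenium catalyst, CH2Cl2, 40 °C), a well-established pairing of a readily dimerising terminal alkene with a non-dimerising vinyl ketone, should give (E)-1-(2,6-dimethoxyphenyl)-9-(3,4-dimethoxyphenyl)non-2-en-1-one F2. Hydrogenation of F2 under the conditions of step 4 leads to 8.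

Step 2. The vinyl ketone may polymerise or dimerise during the oxidation, the filtration and the concentration, and the hindered carbinol may oxidise slowly, which lengthens the exposure. The fallback postpones the oxidation until the alkene is internal; it sets out from 2 and comes back at 8. Alcohol 2 is cross-metathesised with 8-(3,4-dimethoxyphenyl)oct-1-ene F1, made as described for step 3 (same ruthenium catalyst, 1,4-benzoquinone, CH2Cl2, 40 °C). This should give (E)-1-(2,6-dimethoxyphenyl)-9-(3,4-dimethoxyphenyl)non-2-en-1-ol F3. MnO2 oxidation of this allylic, benzylic alcohol gives the β-substituted and therefore non-polymerising enone (E)-1-(2,6-dimethoxyphenyl)-9-(3,4-dimethoxyphenyl)non-2-en-1-one F2, which is hydrogenated as in step 4 to 8.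

Step 5. Dealkylation may stop short, most likely at the second ether beside the ketone once the first phenoxide is chelated to boron, and the liberated catechol may oxidise during work-up. The fallback leaves the low-temperature Lewis-acid manifold for a Brønsted-acid halide melt; it sets out from 8 and comes back at 9. Compound 8 is heated in molten pyridinium chloride at about 190 °C under argon, where chloride removes the methyl groups from the protonated ethers by SN2 attack; dilution with water and extraction then give 9. No compound outside the list is made (F0).

**Further compounds**

F1 | step 3 | 8-(3,4-dimethoxyphenyl)oct-1-ene | C=CCCCCCCc1ccc(OC)c(OC)c1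
F2 | step 3 | (E)-1-(2,6-dimethoxyphenyl)-9-(3,4-dimethoxyphenyl)non-2-en-1-one | COc1cccc(OC)c1C(=O)/C=C/CCCCCCc1ccc(OC)c(OC)c1
F3 | step 2 | (E)-1-(2,6-dimethoxyphenyl)-9-(3,4-dimethoxyphenyl)non-2-en-1-ol | COc1cccc(OC)c1C(O)/C=C/CCCCCCc1ccc(OC)c(OC)c1
F0 | step 5 | none | none
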